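Loading in mol% counts enzyme per substrate charged, so flasks with one charge compare enzyme directly.

| flask | substrate | enzyme | remark |
|---|---|---|---|
| midnight | 0.050 M | 0.05 mol% | run made earlier |
| summer | 0.075 M | 0.05 mol% | run made earlier |
| dawn | 0.10 M | 0.025 mol% | run made earlier |
| flask | 0.10 M | 0.05 mol% |  |

- midnight (time / min: product / %, substrate / %): 6.00: 91.2, 1.7; 10.0: 91.8, 1.1; 15.0: 92.8, 0; 25.0: 91.1, 0; 40.0: 91.4, 2.1; 80.0: 90.3, 0
- summer (time / min: product / %, substrate / %): 12.0: 89.5, 0.5; 25.0: 90.8, 0; 40.0: 90.8, 0; 50.0: 89.7, 0.4; 60.0: 91.4, 0.7; 80.0: 91.1, 0.3
- dawn (time / min: product / %, substrate / %): 15.0: 81.0, 0; 30.0: 80.9, 0.6; 40.0: 80.6, 0; 60.0: 80.9, 0.8; 80.0: 80.5, 0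

(each reading ± 1 percentage point)



- factor on the rate of making product when 5.0% of the substrate are converted if enzyme is charged twice over
- factor on the rate when 5.0% of the substrate are converted if enzyme is charged at 0.01 mol% instead

The earlier runs give yields, not rates: the first midnight sample, at 6.00 min, already reads 1.7% substrate and 91.2% product. The dawn run, at half that loading and with 0.10 M substrate against 0.050 M, reads 81.0% product and 0% substrate at 15.0 min, so in the dawn run substrate has gone elsewhere than to product; two settings differ between these runs.

Two extremes can be solved in the head. Let x be the fraction of substrate left. In one extreme the enzyme route runs proportional to substrate; in the other it runs independent of substrate. In both, its rate is enzyme times a function of substrate. At 5.0% conversion x is 95.0% in either flask, so with one charge the function cancels. The real order is reckoned to lie between, and the reckoning stays unchanged provided enzyme survives. The enzyme factor f, new loading over old, is then 0.200 for the smaller loading and 2.00 for the doubled one.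

The forecast gives 2.3 (1.9 to 2.7) and 0.08 (0.01 to 0.2), judging that “rate is more than proportional to loading”; its smaller factor is lower than f.

The simulation gives 2.00 and 0.200.

    substrate + enzyme ⇌ complex (K = 43.0 /M, k = 1.90 × 10⁵ /M/min)
    complex → enzyme + product (k = 3200 /min)
    2 substrate → homo dimer (k = 2.10 /M/min)

These stand beside the enzyme factors 2.00 and 0.200. In the flask, of the turnover up to 1.00 h, the step to homo dimer had half behind it at 0.181 min and the step from substrate and enzyme to complex at 0.438 min. At 0.100 h the flask holds 0% substrate, 88.5% product, 11.5% homo dimer, counted by the substrate it holds, and 100% of its enzyme free.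

(Readings and results come from a simulation on assumed constants, and the scatter is random.)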